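Side chain numbered C1' (ArCH2) to C8'. Last disconnection: the aryl–Cβ bond of the Z-acrylic acid (Suzuki–Miyaura), giving an aryl pinacol boronate and (Z)-3-iodoacrylic acid. The Z geometry is bought, and no ester has to be cleaved beside the acetate.
Key disconnection: C3'–C4', giving the methyl-capped alkyne ArCH2–C≡C–CH3 and 4-methylpent-3-enal. One flask (syn H–Zr addition, Zr→Zn exchange, ligand-controlled carbonyl addition, Ac2O capture) should deliver the C–C bond, the E C2'=C3' alkene, the (R)-C4' centre and the acetate.
Enabling feature: the array C2'(H)=C3'(CH3)–C4'(H)(OAc), with H on C2' cis to C4' and only a methyl group on C3'. This is the imprint of a syn hydrometalation of a 2-alkyne that places the metal next to methyl, and C1'H2 insulates the alkyne from the benzene ring.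
The alkyne comes from 5-bromo-2-methoxybenzyl bromide and propynyl Grignard reagent, followed by Miyaura borylation. The aldehyde comes from 4-methylpent-3-en-1-ol by Dess–Martin oxidation.
Rings: the benzene ring is bought and no ring of the target is built. The only ring made is the temporary dioxaborolane (on in step 2, off in step 5).

Key step: step 4

Assumption: (−)-MIB is taken to direct the alkenylzinc to the Si face of the aldehyde, as amino-alcohol ligands of this series do with other aldehydes; if the sense proved opposite, (+)-MIB would be used instead.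

Step 1
Reactants: 1 4-bromo-2-(bromomethyl)-1-methoxybenzene; 2 prop-1-yn-1-ylmagnesium bromide
Product: 3 4-bromo-2-(but-2-yn-1-yl)-1-methoxybenzene
Conditions: CuBr·SMe2 (10 mol %), THF, 0 °C to 50 °C
Reagents that add atoms: none
Why: Monovalent-copper-catalysed sp–sp3 cross-coupling of an alkynyl Grignard reagent with a benzylic bromide: the activated benzylic C–Br bond reacts while the aryl C–Br bond is inert, and because the alkyne enters through its own terminus no allenic (SN2') isomer can arise.

Step 2
Reactants: 3 4-bromo-2-(but-2-yn-1-yl)-1-methoxybenzene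
Product: 4 2-[3-(but-2-yn-1-yl)-4-methoxyphenyl]-4,4,5,5-tetramethyl-1,3,2-dioxaborolane
Conditions: B2pin2, Pd(dppf)Cl2 (3 mol %), KOAc, 1,4-dioxane, 80 °C
Reagents that add atoms: bis(pinacolato)diboron, CC1(C)OB(OC1(C)C)B1OC(C)(C)C(C)(C)O1
Why: Miyaura borylation: zerovalent palladium inserts into the aryl C–Br bond and acetate-assisted transmetalation with B2pin2 gives the aryl boronate, KOAc being too weak a base to isomerise the skipped aryl-alkyne to an allene and the internal alkyne being inert to this catalyst.

Step 3
Reactants: 5 4-methylpent-3-en-1-ol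
Product: 6 4-methylpent-3-enal
Conditions: Dess–Martin periodinane, CH2Cl2, 0 °C to rt; cold aq NaHCO3/Na2S2O3 wash; careful concentration at 0 °C, taken up in toluene and used at once
Reagents that add atoms: none
Why: Dess–Martin oxidation: a neutral, base-free oxidation that stops at the aldehyde and should leave the β,γ-double bond where it is, the volatile product being carried on in solution.

Step 4
Reactants: 4 2-[3-(but-2-yn-1-yl)-4-methoxyphenyl]-4,4,5,5-tetramethyl-1,3,2-dioxaborolane; 6 4-methylpent-3-enal
Product: 10 (2E,4R)-1-[2-methoxy-5-(4,4,5,5-tetramethyl-1,3,2-dioxaborolan-2-yl)phenyl]-3,7-dimethylocta-2,6-dien-4-yl acetate, via alkenylzirconocene chloride 7 (not isolated), via alkenyl(methyl)zinc 8 (not isolated), via methylzinc alkoxide 9 (not isolated)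
Conditions: Cp2Zr(H)Cl (1.3 equiv), CH2Cl2, rt; solvent switch to toluene; Me2Zn (1.3 equiv), −65 °C; (−)-MIB (10 mol %), then 6 (1.5 equiv), −30 to 0 °C; Ac2O (3 equiv), DMAP (cat), 0 °C to rt
Reagents that add atoms: acetic anhydride, CC(=O)OC(C)=O (acetyl group of 10); Cp2Zr(H)Cl, [H][Zr](Cl)(C1C=CC=C1)C1C=CC=C1 (zirconocene fragment of 7 only); dimethylzinc, C[Zn]C (MeZn fragment of 8 and 9 only)
Why: Cp2Zr(H)Cl adds H and Zr syn across C2'≡C3', and the slight excess of hydride makes the addition reversible through a second hydrozirconation, so zirconium should settle on C3' beside the small methyl group instead of on C2' beside the o-methoxybenzyl group, which fixes the E geometry (H on C2' cis to the metal) in 7. Me2Zn exchanges Zr for Zn with retention to give 8, whose alkenyl group (faster to transfer than methyl) adds to aldehyde 6 inside the bimetallic zinc amino-alkoxide assembly formed from (−)-MIB through a six-membered transition state, and Ac2O then captures alkoxide 9 as the acetate. The closest known reaction type is the hydrozirconation, zinc transmetalation and amino-alcohol-catalysed enantioselective alkenylation of aldehydes, combined with in situ acylation of the zinc alkoxide. No ring is closed. The only new stereocentre, C4' (R), is controlled by the ligand, which should expose the Si face of 6, while the alkene geometry follows from syn hydrometalation followed by retentive transmetalation and retentive C–C bond formation. The step needs regioselectivity (secured by the methyl against arylmethyl size difference at the alkyne), chemoselectivity (aryl ether, aryl Bpin and the trisubstituted alkene of 6 are inert to Cp2Zr(H)Cl and Me2Zn, and 6 carries the only carbonyl group) and mildness towards the isomerisation-prone β,γ-unsaturated aldehyde (secured by the weakly basic organozinc at low temperature).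

Step 5
Reactants: 10 (2E,4R)-1-[2-methoxy-5-(4,4,5,5-tetramethyl-1,3,2-dioxaborolan-2-yl)phenyl]-3,7-dimethylocta-2,6-dien-4-yl acetate; 11 (Z)-3-iodoacrylic acid
Product: 12 (2Z)-3-{3-[(2E,4R)-4-acetoxy-3,7-dimethylocta-2,6-dien-1-yl]-4-methoxyphenyl}prop-2-enoic acid
Conditions: Pd(OAc)2 (5 mol %), P(o-tol)3 (10 mol %), K3PO4, THF–H2O, rt, dark; then cold 1 M HCl to pH 3
Reagents that add atoms: none
Why: Suzuki–Miyaura coupling: oxidative addition into the electron-poor alkenyl carbon–iodine bond is fast at room temperature and, like transmetalation and reductive elimination, proceeds with retention, so the Z geometry of 11 is transferred, while the bulky P(o-tol)3 ligand and the hindered trisubstituted C2'=C3' alkene should keep zerovalent palladium from ionising the allylic acetate, and the C4' stereocentre is not touched.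

Compound list
1 | 4-bromo-2-(bromomethyl)-1-methoxybenzene | COc1ccc(Br)cc1CBr | starting material
2 | prop-1-yn-1-ylmagnesium bromide | CC#C[Mg]Br | starting material
3 | 4-bromo-2-(but-2-yn-1-yl)-1-methoxybenzene | COc1ccc(Br)cc1CC#CC | intermediate
4 | 2-[3-(but-2-yn-1-yl)-4-methoxyphenyl]-4,4,5,5-tetramethyl-1,3,2-dioxaborolane | COc1ccc(B2OC(C)(C)C(C)(C)O2)cc1CC#CC | intermediate
5 | 4-methylpent-3-en-1-ol | CC(C)=CCCO | starting material
6 | 4-methylpent-3-enal | CC(C)=CCC=O | intermediate
7 | chloro{(2E)-4-[2-methoxy-5-(4,4,5,5-tetramethyl-1,3,2-dioxaborolan-2-yl)phenyl]but-2-en-2-yl}zirconocene (Cp rings written as σ-bonded C5H5 in the SMILES) | COc1ccc(B2OC(C)(C)C(C)(C)O2)cc1C/C=C(\C)[Zr](Cl)(C1C=CC=C1)C1C=CC=C1 | intermediate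
8 | {(2E)-4-[2-methoxy-5-(4,4,5,5-tetramethyl-1,3,2-dioxaborolan-2-yl)phenyl]but-2-en-2-yl}(methyl)zinc | COc1ccc(B2OC(C)(C)C(C)(C)O2)cc1C/C=C(\C)[Zn]C | intermediate
9 | methylzinc (2E,4R)-1-[2-methoxy-5-(4,4,5,5-tetramethyl-1,3,2-dioxaborolan-2-yl)phenyl]-3,7-dimethylocta-2,6-dien-4-olate | COc1ccc(B2OC(C)(C)C(C)(C)O2)cc1C/C=C(\C)[C@@H](CC=C(C)C)O[Zn]C | intermediate
10 | (2E,4R)-1-[2-methoxy-5-(4,4,5,5-tetramethyl-1,3,2-dioxaborolan-2-yl)phenyl]-3,7-dimethylocta-2,6-dien-4-yl acetate | COc1ccc(B2OC(C)(C)C(C)(C)O2)cc1C/C=C(\C)[C@@H](CC=C(C)C)OC(C)=O | intermediate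
11 | (Z)-3-iodoacrylic acid | OC(=O)/C=C\I | starting material
12 | (2Z)-3-{3-[(2E,4R)-4-acetoxy-3,7-dimethylocta-2,6-dien-1-yl]-4-methoxyphenyl}prop-2-enoic acid | COc1ccc(/C=C\C(=O)O)cc1C/C=C(\C)[C@@H](CC=C(C)C)OC(C)=O | target

Total step count: 5. Longest linear sequence: 4 steps (1, 2, 4, 5).

Steps most likely to fail

Step 4. Three processes may go wrong:
- Facial selectivity may be eroded by a ligand-free background addition that the zirconocene by-product promotes.
- The regio-equilibration of the hydrozirconation may stay incomplete, possibly helped by a weak contact of the methoxy oxygen with zirconium.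
- The double bond of 6 may migrate, or 6 may be enolised, in contact with zinc alkoxides.

The fallback forms the same C3'–C4' bond by an asymmetric Nozaki–Hiyama–Kishi coupling, which is non-basic. It sets out from 4 and comes back at 10. Hydrozirconation of 4 to 7 as before is followed by iodinolysis (I2, THF, 0 °C) to the (E)-alkenyl iodide F1, from which a minor regioisomer can be removed by chromatography. F1 and 6 are then joined with CrCl2 precomplexed with a chiral oxazoline–sulfonamide ligand and Et3N, plus catalytic NiCl2, in THF at rt. The ligand enantiomer that leads to Si-face addition is used, and the coupling should give the (R)-allylic alcohol F2. Ac2O, pyridine and DMAP convert F2 into 10.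

Step 5. Zerovalent palladium may ionise the allylic acetate at C4'. The aqueous phosphate may saponify the acetate. Part of the Z geometry may be lost at the alkenylpalladium stage. The fallback changes the order of events so that no allylic ester ever meets palladium or aqueous base. It sets out from 9 and comes back at 12. Alkoxide 9 is quenched with aqueous NH4Cl instead of Ac2O to give the (R)-allylic alcohol F2. Coupling of F2 with 11 under the catalyst of step 5 should give the hydroxy acid F3. Ac2O, pyridine and DMAP acetylate the C4' hydroxyl and transiently the carboxyl group, giving the mixed anhydride F4. The aqueous work-up hydrolyses F4 to 12.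

Step 3. The double bond may migrate into conjugation with the carbonyl group. The volatile aldehyde may be lost on concentration, and it may undergo self-aldolisation on standing. The fallback forms the C3'–C4' bond at the ketone oxidation level, so the free aldehyde is never made. It sets out from 5 and comes back at 10.
- TEMPO and PhI(OAc)2 in MeCN–H2O oxidise 5 to 4-methylpent-3-enoic acid F5.
- (COCl)2 with catalytic DMF converts F5 into the acid chloride F6.
- CuBr·SMe2-catalysed acylation of 7 (made from 4 as in step 4) with F6 should give the dienone F7.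
- Corey–Bakshi–Shibata reduction of F7 with (S)-2-methyl-CBS-oxazaborolidine and catecholborane in toluene at −78 °C should give the (R)-allylic alcohol F2, with the α-methylalkenyl group acting as the large substituent.
- Acetylation of F2 (Ac2O, pyridine, DMAP) gives 10.

Further compounds
F1 | step 4 | 2-{3-[(2E)-3-iodobut-2-en-1-yl]-4-methoxyphenyl}-4,4,5,5-tetramethyl-1,3,2-dioxaborolane | COc1ccc(B2OC(C)(C)C(C)(C)O2)cc1C/C=C(\C)I
F2 | step 4 | (2E,4R)-1-[2-methoxy-5-(4,4,5,5-tetramethyl-1,3,2-dioxaborolan-2-yl)phenyl]-3,7-dimethylocta-2,6-dien-4-ol | COc1ccc(B2OC(C)(C)C(C)(C)O2)cc1C/C=C(\C)[C@@H](CC=C(C)C)O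
F3 | step 5 | (2Z)-3-{3-[(2E,4R)-4-hydroxy-3,7-dimethylocta-2,6-dien-1-yl]-4-methoxyphenyl}prop-2-enoic acid | COc1ccc(/C=C\C(=O)O)cc1C/C=C(\C)[C@@H](CC=C(C)C)O
F4 | step 5 | acetic (2Z)-3-{3-[(2E,4R)-4-acetoxy-3,7-dimethylocta-2,6-dien-1-yl]-4-methoxyphenyl}prop-2-enoic anhydride | COc1ccc(/C=C\C(=O)OC(C)=O)cc1C/C=C(\C)[C@@H](CC=C(C)C)OC(C)=O
F5 | step 3 | 4-methylpent-3-enoic acid | CC(C)=CCC(=O)O
F6 | step 3 | 4-methylpent-3-enoyl chloride | CC(C)=CCC(=O)Cl
F7 | step 3 | (2E)-1-[2-methoxy-5-(4,4,5,5-tetramethyl-1,3,2-dioxaborolan-2-yl)phenyl]-3,7-dimethylocta-2,6-dien-4-one | COc1ccc(B2OC(C)(C)C(C)(C)O2)cc1C/C=C(\C)C(=O)CC=C(C)C
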